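## Retrosynthetic overview

1. Numbering: ring A is C1 (chain)–C2–C3–C4–C5–C6, ring B is C4–C5–C7–C12, ring C is C7–C8–C11–C12, ring D is C8–C9–C10–C11. C1' is the first chain carbon.
2. Feature: on ring A the C1 chain points to the same face as ring B (C7, C12), the concave face of the cis A/B fusion. C1 is therefore fixed by a catalyst on the open arm C5–C6–C1=C2, while the C2–C3 bond is still absent.
3. Key disconnection (ring A): C1–C1' by asymmetric conjugate addition of the chain Grignard reagent, and C2–C3 by Dieckmann attack of the resulting enolate on the C3 ester. The C2 ester, the C3 ketone and the ketal are removed afterwards.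
4. The diester comes from the meso B–C–D anhydride: alkaloid methanolysis tells C4 from C5, Arndt–Eistert homologation inserts C6, and olefination brings C2. Ring B comes from the [2+2] photocycloaddition of maleic anhydride to bicyclo[2.2.0]hex-2-ene, and ring C from a Ramberg–Bäcklund contraction.
5. Ring order: D (purchased) → C → B → A.

Key step: step 14

Assumption: the sense of induction of quinidine (step 7) and of the (R,SP)-diphosphine (step 14) is taken from the empirical models for simple meso anhydrides and linear E-enoates; each has a commercial mirror-image counterpart (quinine, the (S,RP)-ligand) that is used instead if a first run shows the opposite sense.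

## Route

Step 1
Reactants: 1 cis-cyclobutane-1,2-dicarboxylic anhydride
Product: 2 cis-cyclobutane-1,2-diyldimethanol (meso)
Conditions: LiAlH4, THF, 0 °C → reflux; aqueous work-up
Reagents that add atoms: none
Why: Hydride reduction of a cyclic anhydride takes both carbonyl groups to primary alcohols and leaves the purchased cis stereocentres (future C8 and C11) untouched.

Step 2
Reactants: 2 cis-cyclobutane-1,2-diyldimethanol
Product: 3 cis-cyclobutane-1,2-diylbis(methylene) dimethanesulfonate
Conditions: MsCl (2.3 equiv), Et3N, CH2Cl2, 0 °C
Reagents that add atoms: methanesulfonyl chloride, CS(=O)(=O)Cl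
Why: Routine sulfonylation turns both primary hydroxyl groups into leaving groups.

Step 3
Reactants: 3 cis-cyclobutane-1,2-diylbis(methylene) dimethanesulfonate
Product: 4 cis-3-thiabicyclo[3.2.0]heptane
Conditions: Na2S·9H2O, EtOH, reflux
Reagents that add atoms: sodium sulfide nonahydrate, [Na+].[Na+].[S-2]
Why: A double SN2 displacement by sulfide closes the thiolane (5-exo-tet), which the cis arrangement of the two arms favours.

Step 4
Reactants: 4 cis-3-thiabicyclo[3.2.0]heptane
Product: 6 2-chloro-3-thiabicyclo[3.2.0]heptane 3,3-dioxide (racemic; both C–Cl epimers), via α-chloro sulfide 5 (not isolated)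
Conditions: NCS, CH2Cl2, 0 °C → rt; then mCPBA (2.2 equiv), CH2Cl2, 0 °C
Reagents that add atoms: N-chlorosuccinimide, O=C1CCC(=O)N1Cl; 3-chloroperbenzoic acid, OOC(=O)c1cccc(Cl)c1
Why: Pummerer-type α-chlorination of the sulfide followed by immediate peracid oxidation is the standard entry to a Ramberg–Bäcklund substrate, and the C–Cl configuration is irrelevant because that carbon becomes sp2.

Step 5
Reactants: 6 2-chloro-3-thiabicyclo[3.2.0]heptane 3,3-dioxide
Product: 8 cis-bicyclo[2.2.0]hex-2-ene (rings C + D; C7=C12), via episulfone 7 (not isolated)
Conditions: KOt-Bu (2.5 equiv), DMSO, rt; the volatile alkene is taken into pentane, washed with water, dried and used as a titrated solution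
Reagents that add atoms: none
Why: In this Ramberg–Bäcklund reaction, α'-deprotonation, 1,3-displacement of chloride and cheletropic loss of SO2 from 7 contract the thiolane to the cyclobutene ring C, a contraction established for strained cyclobutenes.

Step 6
Reactants: 8 cis-bicyclo[2.2.0]hex-2-ene; 9 maleic anhydride
Product: 10 meso B–C–D ladder anhydride (anti-tricyclo[4.2.0.0^2,5]octane-3,4-dicarboxylic anhydride; all ring fusions cis; anhydride ring exo, that is anti to ring C)
Conditions: hν (medium-pressure Hg lamp, Pyrex), acetophenone (sensitiser), EtOAc–pentane, −10 °C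
Reagents that add atoms: none
Why: In this sensitised [2+2] photocycloaddition triplet 9 should bond to the convex face of 8 (the face of H8 and H11), so that ring B ends anti to ring D, the diradical should close with the anhydride turned away from ring C (exo arms on C4 and C5), and the five-membered anhydride enforces the cis relation of C4 and C5.

Step 7
Reactants: 10 meso B–C–D ladder anhydride
Product: 11 hemiester (CO2Me on C4 and CO2H on C5, both exo; seen from the ring C side of ring B the path C4→C5→C7→C12 runs clockwise; C4 is S and C5 is R)
Conditions: quinidine (1.1 equiv), MeOH (3 equiv), toluene, −55 °C; the alkaloid is recovered by an acid wash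
Reagents that add atoms: methanol, CO
Why: In this cinchona-alkaloid-mediated desymmetrising methanolysis of a meso anhydride the chiral base directs methanol to one enantiotopic carbonyl group (the one on C4, future C3), which fixes the absolute configuration of all six ladder stereocentres at once.

Step 8
Reactants: 11 hemiester
Product: 13 diazoketone (C5–CO–CHN2; CO2Me on C4), via mixed anhydride 12 (not isolated)
Conditions: ClCO2Et, N-methylmorpholine, THF, −15 °C; then Me3SiCHN2 (2 equiv), MeCN, 0 °C → rt
Reagents that add atoms: (trimethylsilyl)diazomethane, C[Si](C)(C)C=[N+]=[N-]; ethyl chloroformate, CCOC(=O)Cl (its atoms stay only in 12)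
Why: This first half of the Arndt–Eistert homologation acylates the diazoalkane with a cold mixed carbonic anhydride, which avoids the acid chloride whose ester/acyl exchange would racemise the hemiester and also avoids epimerisation at C5.

Step 9
Reactants: 13 diazoketone
Product: 15 N-methoxy-N-methyl amide (C5–C6H2–C1(=O)N(OMe)Me; CO2Me on C4), via ketene 14 (not isolated)
Conditions: PhCO2Ag (10 mol %), MeNHOMe·HCl, Et3N, THF, −25 °C → rt, dark
Reagents that add atoms: N,O-dimethylhydroxylamine hydrochloride, CNOC.Cl
Why: In the silver-catalysed Wolff rearrangement C5 migrates with retention onto the former diazo carbon (now C6), and ketene 14 is captured by the hydroxylamine at the former acid carbon (now C1).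

Step 10
Reactants: 15 N-methoxy-N-methyl amide
Product: 16 aldehyde (C5–C6H2–C1HO; CO2Me on C4)
Conditions: i-Bu2AlH (1.05 equiv), THF, −78 °C; aq. potassium sodium tartrate
Reagents that add atoms: none
Why: Hydride reduction of an N-methoxy-N-methyl amide stops at the chelated aluminium hemiaminal, and at −78 °C with one equivalent the amide should react ahead of the hindered cyclobutyl methyl ester.

Step 11
Reactants: 16 aldehyde
Product: 17 ladder diester (methyl ester C3 on C4; (E)-4-methoxy-4-oxobut-2-enyl arm C6–C1=C2–CO2Me on C5; both arms cis and exo on ring B)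
Conditions: (MeO)2P(O)CH2CO2Me (1.2 equiv), NaH (1.1 equiv), THF, 0 °C
Reagents that add atoms: trimethyl phosphonoacetate, COC(=O)CP(=O)(OC)OC
Why: The Horner–Wadsworth–Emmons olefination with a stabilised phosphonate should give the E-enoate, and the phosphonate anion is too weak a base to epimerise C4.

Step 12
Reactants: 18 2,2-dimethyl-1,3-dioxan-5-ol; 19 1,8-dibromooctane
Product: 20 5-(8-bromooctyloxy)-2,2-dimethyl-1,3-dioxane
Conditions: NaH, DMF, 0 °C; then 19 (4 equiv), rt
Reagents that add atoms: none
Why: In this Williamson ether synthesis on a primary bromide the excess of dibromide suppresses double alkylation.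

Step 13
Reactants: 20 5-(8-bromooctyloxy)-2,2-dimethyl-1,3-dioxane
Product: 21 8-(2,2-dimethyl-1,3-dioxan-5-yloxy)octylmagnesium bromide (titrated Et2O solution)
Conditions: Mg turnings, I2 (trace), Et2O, reflux
Reagents that add atoms: magnesium, [Mg]
Why: Magnesium inserts into the primary C–Br bond to form the Grignard reagent, and the ether and ketal groups are inert to organomagnesium species.

Step 14
Reactants: 17 ladder diester; 21 8-(2,2-dimethyl-1,3-dioxan-5-yloxy)octylmagnesium bromide
Product: 24 ring A β-keto ester (C3 ketone; C2 methyl ester trans to the chain; chain on C1 cis to ring B; C1 is R), via magnesium ester enolate 22 (not isolated), via magnesium β-keto ester enolate 23 (not isolated)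
Conditions: CuBr·SMe2 (5 mol %), (R)-1-[(SP)-2-(diphenylphosphino)ferrocenyl]ethyldicyclohexylphosphine (6 mol %), t-BuOMe, −75 °C, 21 (1.15 equiv) added slowly; then THF, −75 → 0 °C; sat. aq. NH4Cl
Reagents that add atoms: none
Why: After transmetallation from 21 the ligated monovalent copper alkyl forms a π-complex with C1=C2 of 17 while magnesium holds the enoate carbonyl oxygen; slippage to a σ-bound trivalent copper centre on C1 and reductive elimination make C1–C1' and release the regiodefined bromomagnesium enolate 22. The closest known reaction types are the copper–ferrocenyl diphosphine catalysed asymmetric conjugate addition of Grignard reagents to acyclic E-enoates, whose magnesium enolates have been trapped intramolecularly, and the tandem conjugate addition–Dieckmann cyclisation of organocopper reagents with enoate esters; here the two are run in one flask. On warming, C2 of 22 attacks the ester carbon C3 in a 6-(enolexo)-exo-trig closure of ring A, methoxide is expelled and at once deprotonates C2, so the product rests as the chelated enolate 23, which the slight excess of 21 should not attack. C1 is set by the ligand, which should steer the alkyl group to the Re face of C1 (chain cis to ring B after closure) with little interference from C5, the nearest resident stereocentre, two bonds away; C2 settles trans to the chain by keto–enol equilibration and is deleted in step 15. The step needs 1,4- before 1,2-addition and the enoate before the C3 ester, which ligand-accelerated catalysis at −75 °C and the hindered secondary cyclobutyl position of the C3 ester should secure, and it needs a single Dieckmann direction, which follows because only C2 ever becomes an enolate. Because C3 and C6 leave ring B from the same exo face, the enolate carbon reaches C3 without strain and a trans A/B fusion is geometrically out of reach, and the wholly polar sequence spares the ladder from ring-opening pathways.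

Step 15
Reactants: 24 ring A β-keto ester
Product: 26 ring A ketone (C3=O; C2 now CH2; chain on C1 cis to ring B), via β-keto acid 25 (not isolated)
Conditions: LiOH·H2O (3 equiv), THF–MeOH–H2O, rt; cold aq. citric acid to pH 4, extraction into toluene; 60 °C
Reagents that add atoms: lithium hydroxide, [Li+].[OH-] (its oxygen stays only in 25)
Why: Saponification and then decarboxylation of the β-keto acid through its cyclic six-membered transition state run far below the temperature at which bicyclo[2.2.0]hexane units open, erase C2, and leave the enolisable C4 cis because the cis-fused bicyclo[4.2.0]octanone is the more stable epimer.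

Step 16
Reactants: 26 ring A ketone
Product: 27 C3 tosylhydrazone (C=N geometry not defined)
Conditions: TsNHNH2 (1.1 equiv), MeOH, 40 °C
Reagents that add atoms: 4-methylbenzenesulfonohydrazide, Cc1ccc(cc1)S(=O)(=O)NN
Why: The ketone condenses with the sulfonyl hydrazide without added acid, so the ketal should survive.

Step 17
Reactants: 27 C3 tosylhydrazone
Product: 30 acetonide of the target (C3 now CH2; C1 becomes S by a change of priorities only), via N-boryl tosylhydrazine 28 (not isolated), via alkyl diazene 29 (not isolated)
Conditions: catecholborane (2 equiv), CHCl3, −10 °C → rt; NaOAc·3H2O (3 equiv), 60 °C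
Reagents that add atoms: catecholborane, B1Oc2ccccc2O1 (its atoms stay only in 28)
Why: In this Caglioti-type tosylhydrazone deoxygenation in its catecholborane form, hydride adds to C=N, acetate triggers loss of sulfinate from 28, and diazene 29 extrudes N2 to leave CH2 at C3 under nearly neutral conditions at about 60 °C.

Step 18
Reactants: 30 acetonide of the target
Product: 31 CNP0193334.1, 2-O-alkyl glycerol ether of the [3]-ladderane octyl chain
Conditions: 1 M aq. HCl, THF–MeOH, rt
Reagents that add atoms: none
Why: Acid-catalysed ketal hydrolysis frees the 1,3-diol, while the saturated ladder and the dialkyl ether are inert to dilute acid.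

## Compound list

1 | cis-cyclobutane-1,2-dicarboxylic anhydride (ring D) | O=C1OC(=O)[C@H]2CC[C@@H]12 | starting material
2 | cis-cyclobutane-1,2-diyldimethanol | OC[C@H]1CC[C@H]1CO | intermediate
3 | cis-cyclobutane-1,2-diylbis(methylene) dimethanesulfonate | CS(=O)(=O)OC[C@H]1CC[C@H]1COS(C)(=O)=O | intermediate
4 | cis-3-thiabicyclo[3.2.0]heptane | S1C[C@H]2CC[C@H]2C1 | intermediate
5 | 2-chloro-3-thiabicyclo[3.2.0]heptane (racemic, C–Cl undefined) | S1C[C@H]2CC[C@H]2C1Cl | intermediate
6 | 2-chloro-3-thiabicyclo[3.2.0]heptane 3,3-dioxide (racemic, C–Cl undefined) | O=S1(=O)C[C@H]2CC[C@H]2C1Cl | intermediate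
7 | episulfone bridging C7 and C12 (drawn anti to ring D; orientation immaterial) | O=S1(=O)[C@@H]2[C@H]1[C@H]1CC[C@@H]21 | intermediate
8 | cis-bicyclo[2.2.0]hex-2-ene | C1=C[C@H]2CC[C@@H]12 | intermediate
9 | maleic anhydride | O=C1C=CC(=O)O1 | starting material
10 | meso B–C–D ladder anhydride (exo, all fusions cis, anti) | O=C4[C@@H]2[C@H](C(=O)O4)[C@H]1[C@@H]3CC[C@@H]3[C@@H]21 | intermediate
11 | hemiester (CO2Me on C4, CO2H on C5) | COC(=O)[C@@H]2[C@H](C(=O)O)[C@H]1[C@@H]3CC[C@@H]3[C@@H]21 | intermediate
12 | mixed ethyl carbonic anhydride of 11 | COC(=O)[C@@H]2[C@H](C(=O)OC(=O)OCC)[C@H]1[C@@H]3CC[C@@H]3[C@@H]21 | intermediate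
13 | diazoketone on C5 | COC(=O)[C@@H]2[C@H](C(=O)C=[N+]=[N-])[C@H]1[C@@H]3CC[C@@H]3[C@@H]21 | intermediate
14 | ketene on C5 (C6H=C1=O) | COC(=O)[C@@H]2[C@H](C=C=O)[C@H]1[C@@H]3CC[C@@H]3[C@@H]21 | intermediate
15 | N-methoxy-N-methyl amide | COC(=O)[C@@H]2[C@H](CC(=O)N(C)OC)[C@H]1[C@@H]3CC[C@@H]3[C@@H]21 | intermediate
16 | aldehyde (C5–CH2–CHO) | COC(=O)[C@@H]2[C@H](CC=O)[C@H]1[C@@H]3CC[C@@H]3[C@@H]21 | intermediate
17 | ladder diester with E-enoate arm | COC(=O)[C@@H]2[C@H](C/C=C/C(=O)OC)[C@H]1[C@@H]3CC[C@@H]3[C@@H]21 | intermediate
18 | 2,2-dimethyl-1,3-dioxan-5-ol | OC1COC(C)(C)OC1 | starting material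
19 | 1,8-dibromooctane | BrCCCCCCCCBr | starting material
20 | 5-(8-bromooctyloxy)-2,2-dimethyl-1,3-dioxane | BrCCCCCCCCOC1COC(C)(C)OC1 | intermediate
21 | 8-(2,2-dimethyl-1,3-dioxan-5-yloxy)octylmagnesium bromide | Br[Mg]CCCCCCCCOC1COC(C)(C)OC1 | intermediate
22 | bromomagnesium ester enolate at C2 (C=C geometry immaterial) | COC(=O)[C@@H]2[C@H](C[C@@H](CCCCCCCCOC4COC(C)(C)OC4)C=C(OC)O[Mg]Br)[C@H]1[C@@H]3CC[C@@H]3[C@@H]21 | intermediate
23 | bromomagnesium enolate of the β-keto ester | CC1(C)OCC(CO1)OCCCCCCCC[C@H]1C(C(=O)OC)=C(O[Mg]Br)[C@@H]2[C@H](C1)[C@H]1[C@@H]3CC[C@@H]3[C@@H]21 | intermediate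
24 | ring A β-keto ester | CC1(C)OCC(CO1)OCCCCCCCC[C@H]1[C@H](C(=O)OC)C(=O)[C@@H]2[C@H](C1)[C@H]1[C@@H]3CC[C@@H]3[C@@H]21 | intermediate
25 | ring A β-keto acid | CC1(C)OCC(CO1)OCCCCCCCC[C@H]1[C@H](C(=O)O)C(=O)[C@@H]2[C@H](C1)[C@H]1[C@@H]3CC[C@@H]3[C@@H]21 | intermediate
26 | ring A ketone (C3=O) | CC1(C)OCC(CO1)OCCCCCCCC[C@H]1CC(=O)[C@@H]2[C@H](C1)[C@H]1[C@@H]3CC[C@@H]3[C@@H]21 | intermediate
27 | C3 tosylhydrazone | CC1(C)OCC(CO1)OCCCCCCCC[C@H]1CC(=NNS(=O)(=O)c4ccc(C)cc4)[C@@H]2[C@H](C1)[C@H]1[C@@H]3CC[C@@H]3[C@@H]21 | intermediate
28 | N-boryl tosylhydrazine (C3 undefined) | CC1(C)OCC(CO1)OCCCCCCCC[C@H]1CC(N(NS(=O)(=O)c4ccc(C)cc4)B5Oc6ccccc6O5)[C@@H]2[C@H](C1)[C@H]1[C@@H]3CC[C@@H]3[C@@H]21 | intermediate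
29 | alkyl diazene at C3 (C3 undefined) | CC1(C)OCC(CO1)OCCCCCCCC[C@H]1CC(N=N)[C@@H]2[C@H](C1)[C@H]1[C@@H]3CC[C@@H]3[C@@H]21 | intermediate
30 | acetonide of the target | CC1(C)OCC(CO1)OCCCCCCCC[C@H]1CC[C@@H]2[C@H](C1)[C@H]1[C@@H]3CC[C@@H]3[C@@H]21 | intermediate
31 | CNP0193334.1 | OCC(CO)OCCCCCCCC[C@H]1CC[C@@H]2[C@H](C1)[C@H]1[C@@H]3CC[C@@H]3[C@@H]21 | target

## Step count and risks

Total step count: 18. Longest linear sequence: 16 (steps 1–11 and 14–18); steps 12 and 13 form the side branch.

**Step 14.**
- What may go wrong: the magnesium enolate may close ring A sluggishly, the residual Grignard reagent may add 1,2 to an ester on warming, or the bulky ladder substituent on C6 may erode the facial selectivity at C1.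
- Fallback (from 17 and 21, back at 24): the two bond formations are uncoupled.
  - The conjugate addition is run as above but quenched with methanol at −75 °C, which should give the open-chain diester F1.
  - Its minor C1 epimer is a diastereomer and can be removed by chromatography at this stage.
  - A separate Dieckmann condensation of F1 with KOt-Bu in THF at 0 °C is reversible. Only closure through C2 leaves an acidic C–H between two carbonyl groups, so the equilibrium should drain to 24, where the route is rejoined.

**Step 17.**
- What may go wrong: the diazene may decay homolytically. That would place spin density on C3 next to ring B and open the ladder by β-scission.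
- Fallback (from 27, back at 30): deoxygenation by elimination and then concerted reduction.
  - A Shapiro reaction (n-BuLi, 2.2 equiv, THF–TMEDA, −78 → 0 °C, water quench) deprotonates the less hindered C2 side and runs through carbanionic species only. It should give the C2=C3 cyclohexene F2.
  - Diimide, generated from dipotassium azodicarboxylate and acetic acid in MeOH at 0 °C → rt, saturates F2 by concerted hydrogen transfer. No stereocentre is at stake, and the route is rejoined at 30.

**Step 6.**
- What may go wrong: the anti/syn selectivity across the new ring B may be poor, the excited anhydride may dimerise, the sensitiser may form oxetanes, or the volatile alkene may be lost by evaporation.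
- Fallback (from 8, back at 10): the 2π partner is changed to a chromophore that needs no sensitiser and gives crystalline adducts.
  - Direct irradiation (Pyrex) of 8 with maleimide in MeCN should give the exo ladder imide F3, which is purified by crystallisation.
  - Hydrolysis with 2 M NaOH at 70 °C and acidification lead to the cis-diacid F4.
  - Dehydration of F4 with acetic anhydride at 50 °C closes the anhydride 10, where the route is rejoined.

## Further compounds

F1 | step 14 | open-chain diester (chain on C1, C2H2–CO2Me, CO2Me on C4) | COC(=O)[C@@H]2[C@H](C[C@@H](CCCCCCCCOC4COC(C)(C)OC4)CC(=O)OC)[C@H]1[C@@H]3CC[C@@H]3[C@@H]21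
F2 | step 17 | C2=C3 cyclohexene acetonide | CC1(C)OCC(CO1)OCCCCCCCC[C@H]1C=C[C@@H]2[C@H](C1)[C@H]1[C@@H]3CC[C@@H]3[C@@H]21
F3 | step 6 | meso exo ladder imide | O=C4[C@@H]2[C@H](C(=O)N4)[C@H]1[C@@H]3CC[C@@H]3[C@@H]21
F4 | step 6 | meso exo ladder cis-diacid | OC(=O)[C@@H]2[C@H](C(=O)O)[C@H]1[C@@H]3CC[C@@H]3[C@@H]21
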